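The trap in repeating this run is to read the order in catalyst from one late pair of readings that happen to match.

| flask | substrate | partner | free catalyst | added ligand | remark |
|---|---|---|---|---|---|
| alder | 0.050 M | 1 equiv | 13 mol% | 14 mM | run made earlier |
| ash | 0.050 M | 1 equiv | 21 mol% | 14 mM | run made earlier |
| flask | 0.050 M | 1.00 equiv | 9.6 mol% | 14 mM |  |

- alder (time / min: product / %, substrate / %): 6.00: 32, 70; 20.0: 59, 42; 30.0: 72, 29; 50.0: 81, 19; 80.0: 85, 12
- ash (time / min: product / %, substrate / %): 15.0: 66, 37; 30.0: 79, 21; 40.0: 85, 16; 60.0: 90, 10; 80.0: 95, 8

(standard deviation of a reading: 2 percentage points)



1. factor on the rate of making product when 20% of the substrate are converted if free catalyst is charged twice over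
2. factor on the rate when 20% of the substrate are converted if free catalyst is charged at 2 mol% instead

At 20% conversion, substrate and partner stand at the same fractions of their charges whatever the loading, and the added ligand charge is unchanged. So I take each asked factor as the loading ratio raised to one power.

My first way uses the substrate column. With equal charges, partner tracks substrate, so one over the fraction left, minus one, divided by time, gives a second-order constant. Averaged over each run:

alder: 0.0798 min⁻¹

ash: 0.133 min⁻¹

ln(constant ratio) / ln(loading ratio) = 1.06

This is the catalyst order, the power that turns a loading ratio into a rate factor at equal conversion, here a reading that carries the scatter of its runs.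

My second way uses the product column. The alder run shows 85% at 80.0 min, and the ash run shows 85% at 40.0 min:

ln(time ratio) / ln(loading ratio) = 1.45

The ways part, the second standing higher. The second one cheats: the alder run gains just 4 percentage points over its last 30.0 min, while a reading scatters by 2 points, so its arrival time is poorly held. The first rests on 10 readings, and I commit to it:

doubled: 2.09

at 2 mol%: 0.189

The forecast gives 2.05 and 0.19, and it says “the catalyst order is about 1.1”; my doubling factor stands slightly higher than its own.

The simulation gives 2.20 and 0.175.

    substrate + partner + free catalyst → product + free catalyst, rate k1*[substrate]*[partner]*[free catalyst]/(1 + ([substrate]/sat1)) (0.0630 M, k = 460 M⁻² min⁻¹)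
    free catalyst → spent catalyst (k = 1.20 × 10⁻⁴ min⁻¹)
    free catalyst + added ligand ⇌ idle complex (K = 35.0 M⁻¹, k = 5.20 M⁻¹ min⁻¹)

The order 1.06 gave 2.09 against 2.20 for the doubling, and 0.189 against 0.175 for the flask charged at 2 mol%. In this flask at 0.195 h, free catalyst has a half-life of 0.18 h by the forward binding to added ligand alone, shorter than the 0.36 h of partner by the product step, and the idle complex it forms is an off-cycle form, no resting state of the round. At 20% conversion this flask has 80.3% of its catalyst free, and the flask charged at 2 mol% has 67.6%.

The readings were generated by integration for an exercise, and the scatter is random.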